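I want two rate constants per temperature for one molecule of D, and the first can be read straight from the D columns.

| setting | Thursday's | Tuesday's | Saturday's | autumn | dawn | noon |
|---|---|---|---|---|---|---|
| D | 0.42 M | 0.66 M | 0.30 M | 0.30 M | 0.30 M | 0.30 M |
| Q | 30 mM | 30 mM | 60 mM | 30 mM | 30 mM | 30 mM |
| temperature | −5 °C | 8 °C | −5 °C | 0 °C | 15 °C |  |
| remark | run made earlier | run made earlier | run made earlier |  |  | at 0 °C until 2.5 min, from then on at 15 °C |
| time |  |  |  | 12 min | 12 min | 12 min |

| run | time / min | J / % | D / % |
|---|---|---|---|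
| Thursday's | 1.00 | 2.5 | 97.1 |
| Thursday's | 2.50 | 0 | 93.1 |
| Thursday's | 6.00 | 0.8 | 86.5 |
| Thursday's | 15.0 | 2.4 | 70.1 |
| Tuesday's | 4.00 | 1.9 | 58.1 |
| Tuesday's | 8.00 | 7.9 | 34.4 |
| Tuesday's | 10.0 | 10.6 | 26.0 |
| Tuesday's | 15.0 | 18.8 | 14.3 |
| Saturday's | 1.00 | 0 | 97.9 |
| Saturday's | 2.50 | 1.0 | 94.3 |
| Saturday's | 6.00 | 0 | 85.2 |
| Saturday's | 15.0 | 3.1 | 70.3 |

(each reading ± 1 percentage point)

- the flask that comes out highest in amount of J, in percent of the D charged, or "all alike" when all lie within 1.5 percentage points (autumn / dawn / noon / all alike)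
- J at the end, in percent of the D charged, autumn
- J at the end, in percent of the D charged, dawn
- J at the end, in percent of the D charged, noon

- a reading or a percentage of J counts all its forms, free or not

At 15.0 min, Thursday's run keeps 70.1% of its D and Saturday's 70.3%, although Saturday's has twice the Q and a different [D]. So I take the loss of D as first order. Thursday's gives k = 0.0237 /min at −5 °C and Tuesday's gives 0.130 /min at 8 °C. Stepping geometrically in temperature, I get 0.0455 /min at 0 °C and 0.324 /min at 15 °C.

In Tuesday's run J trails the loss of D, so I let a molecule that has left D wait in a pool, counted as whatever is neither D nor J. Its chance per minute of becoming J is what I call h. Late in Tuesday's run, J gained over mean pool and time gives 0.0250 /min. The two cold runs together give 0.0136 /min. The same stepping gives 0.0172 /min at 0 °C and 0.0347 /min at 15 °C, the hand-over rate of the pool. In my estimate for dawn this is the rate-limiting step.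

The chance of having crossed both steps by time t is:

J = 1 − (k·exp(−ht) − h·exp(−kt))/(k − h)

autumn: 4.40%

dawn: 26.4%

noon: 10.8% has left D at the change, and the two groups together give 20.9%

The weak link is the cold h, which rests on final J readings of 2.4% and 3.1%, each with a scatter of 1 percentage point, from runs that differ in Q. Taken separately, Thursday's run puts h at 15 °C at 0.0377 /min and Saturday's at 0.0323 /min. Dawn then moves between 24.8% and 28.3%. My central dawn stands above noon by 5.5 points, against a margin of 1.5 points.

The forecast names dawn, with autumn 3.9%, dawn 30% and noon 24%. Its ground is “J lags far behind D loss, so an unseen intermediate builds up”. Its dawn stands above mine, and it puts the second step at −5 °C at roughly 0.01/min, where I have 0.0136 /min.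

The flasks give dawn as highest: autumn 4.23%, dawn 26.1%, noon 22.2%.

    D → X (k = 5.10 × 10⁻⁴ /s, Ea = 74.0 kJ/mol)
    Q + X → Q + J (k = 0.0190 /M/s, Ea = 54.0 kJ/mol)
    D → G (k = 3.00 × 10⁻⁴ /s, Ea = 93.0 kJ/mol)
    2 Q ⇌ E, settled at all times (K = 7.40 /M, ΔH = 19.0 kJ/mol)
    Z ⇌ J, rate k5*(cs5 - [J]) while solid is left; crystals form when [J] > cs5 (solubility = 0.190 M, k = 0.0240 /s)
    (constants at 0 °C)

Now the neighbour: noon read at 50 min. I carry h forward from noon's J at 12.0 min and get 79.2%. That flask gives 52.1%. My pool was one lump, but noon's at 12.0 min holds G at 44.4% beside X at 29.2%. In the flask read at 50.0 min, G stands at 46.4% and X at 1.52%.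

All runs were generated by integration with constants of no real substance, and the scatter is random.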